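**Retrosynthetic overview**

- The target is cut first at its two 4-hydroxybenzoate C–O bonds, back to a triol; these are made last by a double Mitsunobu esterification with unprotected 4-hydroxybenzoic acid, and no protecting group is used in the route.
- The (E)-3-hydroxyprop-1-enyl chain on C5 of ring A comes from a C5 formyl group by Wittig olefination and ester reduction.
- Feature and key disconnection: in ring B (O1–C2–C3–C3a–C7a) C3 carries a CH2O carbon and the neighbouring C2 carries O1 and the syringyl ring C. The C3–CH2 and O1–C2 bonds are cut together, back to formaldehyde and an (E)-2-hydroxystilbene whose C2=C3 double bond joins ring A to ring C.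
- The stilbene keeps the ring C 4-hydroxyl free, so that C3 is the β-carbon of a 4-hydroxystyrene and C2 becomes a para-quinone methide, and carries a formyl group on ring A para to the trapping phenol. It comes from a Heck coupling of 5-iodovanillin with 4-vinylsyringol, itself made from syringaldehyde.
- Ring order: rings A and C are bought; ring B is the only ring formed, in the key step, together with both stereocentres.

Key step: step 3

Labels: benzofuran numbering of the target (O1, C2, C3, C3a, C4–C7, C7a) is used for all intermediates, the stilbene included. Ring A is the benzo ring, ring B the dihydrofuran ring, ring C the 4-hydroxy-3,5-dimethoxyphenyl ring on C2.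

Assumption: the sense of induction of the confined acid cannot be predicted with confidence. The route takes the catalyst antipode (from (R)- or (S)-BINOL) that delivers formaldehyde to the Re face of C3.

**Route**

Step 1
Reactants: 1 syringaldehyde
Product: 2 4-vinylsyringol (4-ethenyl-2,6-dimethoxyphenol)
Conditions: Ph3PCH3Br (3 equiv), KOtBu (3 equiv), THF, 0 °C to rt; aq. NH4Cl; used fresh
Reagents that add atoms: methyltriphenylphosphonium bromide, C[P+](c1ccccc1)(c1ccccc1)c1ccccc1.[Br-]
Why: Wittig methylenation with the unstabilised ylide Ph3P=CH2, used in excess so that one equivalent is spent on the phenol, should convert the aldehyde of the phenoxide into the vinyl group, a standard way to 4-vinylphenols.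

Step 2
Reactants: 2 4-vinylsyringol; 3 5-iodovanillin
Product: 4 4-hydroxy-3-[(E)-2-(4-hydroxy-3,5-dimethoxyphenyl)ethenyl]-5-methoxybenzaldehyde
Conditions: Pd(OAc)2 (5 mol%), P(o-tol)3 (10 mol%), Et3N, DMF, 90 °C, argon, dark
Reagents that add atoms: none
Why: Mizoroki–Heck reaction, in which zerovalent palladium inserts into the C–I bond of 3, the terminal alkene of 2 inserts syn with the aryl group going to the unsubstituted carbon, and syn β-hydride elimination should give the (E)-stilbene, free phenols being tolerated with an amine base.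

Step 3
Reactants: 4 4-hydroxy-3-[(E)-2-(4-hydroxy-3,5-dimethoxyphenyl)ethenyl]-5-methoxybenzaldehyde
Product: 6 (2S,3R)-2-(4-hydroxy-3,5-dimethoxyphenyl)-3-(hydroxymethyl)-7-methoxy-2,3-dihydro-1-benzofuran-5-carbaldehyde, via para-quinone methide 5 (not isolated)
Conditions: (CH2O)n (1.5 equiv), confined chiral imino-imidodiphosphoric acid (iIDP type, BINOL-derived, 5 mol%), CHCl3, −20 °C to rt, dark; then Et3N, MeOH
Reagents that add atoms: formaldehyde (from paraformaldehyde), C=O
Why: Proposed new method: the confined acid protonates formaldehyde in its chiral pocket and C3, the β-carbon of the 4-hydroxystyrene made up of ring C and the C2=C3 bond, adds to it through its Re face, which forms the C3–CH2OH bond, sets C3 (R) under catalyst control and leaves the para-quinone methide 5. The closest known reaction type is the catalytic asymmetric intermolecular Prins reaction of styrenes with paraformaldehyde under confined chiral acids, in which a second formaldehyde closes a 1,3-dioxane; here the phenol on C7a intercepts the cation instead. Ring B is closed by acid-catalysed oxa-1,6-addition of that phenol to C2 of 5, a 5-exo-trig closure with respect to the exocyclic C2=C double bond of the quinone methide, which forms O1–C2 and restores the aromatic ring C. C2 is set in this closure by the C3 centre: ring C ends up anti to the CH2OH arm (2S, trans), and because the O1–C2 bond of a 4-hydroxybenzyl aryl ether can re-ionise under the acid while C3 cannot epimerise, any cis isomer should drain to trans. The step needs C3 and not C2 to be the nucleophilic carbon; this is secured by the free ring C hydroxyl, a coplanar para donor that would be twisted out of conjugation by its two ortho methoxy groups if it were alkylated, set against the C7a phenol, whose lone pair is drawn into the para formyl group. It also needs attack by the alkene in preference to the arenes, which is helped by every position ortho or para to either phenol being substituted.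

Step 4
Reactants: 6 (2S,3R)-2-(4-hydroxy-3,5-dimethoxyphenyl)-3-(hydroxymethyl)-7-methoxy-2,3-dihydro-1-benzofuran-5-carbaldehyde
Product: 7 ethyl (E)-3-[(2S,3R)-2-(4-hydroxy-3,5-dimethoxyphenyl)-3-(hydroxymethyl)-7-methoxy-2,3-dihydro-1-benzofuran-5-yl]prop-2-enoate
Conditions: Ph3P=CHCO2Et (1.3 equiv), toluene, 60 °C
Reagents that add atoms: ethyl (triphenylphosphoranylidene)acetate, CCOC(=O)C=P(c1ccccc1)(c1ccccc1)c1ccccc1
Why: Wittig reaction with a stabilised ylide, which is (E)-selective with aromatic aldehydes and too weakly basic to deprotonate the hindered phenol or to disturb C2 and C3.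

Step 5
Reactants: 7 ethyl (E)-3-[(2S,3R)-2-(4-hydroxy-3,5-dimethoxyphenyl)-3-(hydroxymethyl)-7-methoxy-2,3-dihydro-1-benzofuran-5-yl]prop-2-enoate
Product: 8 4-[(2S,3R)-3-(hydroxymethyl)-5-[(E)-3-hydroxyprop-1-enyl]-7-methoxy-2,3-dihydro-1-benzofuran-2-yl]-2,6-dimethoxyphenol
Conditions: i-Bu2AlH (5 equiv), THF–toluene, −78 to 0 °C; aq. KNaC4H4O6
Reagents that add atoms: none
Why: 1,2-reduction of the α,β-unsaturated ester with i-Bu2AlH, the standard conversion of cinnamates of phenolic 2-aryl-dihydrobenzofurans into cinnamyl alcohols, with extra hydride to cover the phenol and the alcohol and no stereocentre at risk.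

Step 6
Reactants: 8 4-[(2S,3R)-3-(hydroxymethyl)-5-[(E)-3-hydroxyprop-1-enyl]-7-methoxy-2,3-dihydro-1-benzofuran-2-yl]-2,6-dimethoxyphenol; 9 4-hydroxybenzoic acid (3 equiv)
Product: 10 quiquesetinerviusin B
Conditions: PPh3 (2.5 equiv), DIAD (2.5 equiv, slow addition), THF, 0 °C to rt
Reagents that add atoms: none
Why: Double Mitsunobu esterification, in which each primary alcohol is activated as its alkoxyphosphonium salt and displaced (SN2, no stereocentre involved) by the carboxylate of 9, which is about five pKa units more acidic than any phenol present, so that the phenols of 9, of the product and of ring C (shielded further by its two ortho methoxy groups) should stay unalkylated.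

**Compound list**

1 | syringaldehyde (4-hydroxy-3,5-dimethoxybenzaldehyde) | COc1cc(C=O)cc(OC)c1O | starting material
2 | 4-vinylsyringol (4-ethenyl-2,6-dimethoxyphenol) | COc1cc(C=C)cc(OC)c1O | intermediate
3 | 5-iodovanillin (4-hydroxy-3-iodo-5-methoxybenzaldehyde) | COc1cc(C=O)cc(I)c1O | starting material
4 | 4-hydroxy-3-[(E)-2-(4-hydroxy-3,5-dimethoxyphenyl)ethenyl]-5-methoxybenzaldehyde | COc1cc(C=O)cc(/C=C/c2cc(OC)c(O)c(OC)c2)c1O | intermediate
5 | 4-[(2R)-2-(5-formyl-2-hydroxy-3-methoxyphenyl)-3-hydroxypropylidene]-2,6-dimethoxycyclohexa-2,5-dien-1-one (para-quinone methide) | COc1cc(C=O)cc([C@H](CO)C=C2C=C(OC)C(=O)C(OC)=C2)c1O | intermediate (not isolated)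
6 | (2S,3R)-2-(4-hydroxy-3,5-dimethoxyphenyl)-3-(hydroxymethyl)-7-methoxy-2,3-dihydro-1-benzofuran-5-carbaldehyde | COc1cc([C@H]2Oc3c(OC)cc(C=O)cc3[C@@H]2CO)cc(OC)c1O | intermediate
7 | ethyl (E)-3-[(2S,3R)-2-(4-hydroxy-3,5-dimethoxyphenyl)-3-(hydroxymethyl)-7-methoxy-2,3-dihydro-1-benzofuran-5-yl]prop-2-enoate | COc1cc([C@H]2Oc3c(OC)cc(/C=C/C(=O)OCC)cc3[C@@H]2CO)cc(OC)c1O | intermediate
8 | 4-[(2S,3R)-3-(hydroxymethyl)-5-[(E)-3-hydroxyprop-1-enyl]-7-methoxy-2,3-dihydro-1-benzofuran-2-yl]-2,6-dimethoxyphenol | COc1cc([C@H]2Oc3c(OC)cc(/C=C/CO)cc3[C@@H]2CO)cc(OC)c1O | intermediate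
9 | 4-hydroxybenzoic acid | OC(=O)c1ccc(O)cc1 | starting material
10 | quiquesetinerviusin B, [(2S,3R)-2-(4-hydroxy-3,5-dimethoxyphenyl)-5-[(E)-3-(4-hydroxybenzoyloxy)prop-1-enyl]-7-methoxy-2,3-dihydro-1-benzofuran-3-yl]methyl 4-hydroxybenzoate | COc1cc([C@H]2Oc3c(OC)cc(/C=C/COC(=O)c4ccc(O)cc4)cc3[C@@H]2COC(=O)c2ccc(O)cc2)cc(OC)c1O | target

**Step count and risks**

Total: 6 steps. Longest linear sequence: 6 steps (1 → 2 → 4 → 6 → 7 → 8 → 10).

Steps most likely to fail:

1. Step 3 (proposed new method).
 - What may go wrong: proton transfer to the alkene may outrun formaldehyde transfer, giving ring closure without the one-carbon arm or acid-induced dimerisation of the stilbene. Formaldehyde may be attacked by C2 in place of C3. Facial selectivity may be poor in a pocket that also binds two phenols and an aldehyde. A second formaldehyde may be taken up, as a dioxane or on ring C. Reversible loss of formaldehyde from 5 may erode the enantiomeric purity.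
 - Fallback (known chemistry; sets out from 3 and 1, returns at 8): ring B is closed by enantioselective intramolecular C–H insertion of a rhodium carbenoid, an established way to 2-aryl-2,3-dihydrobenzofuran-3-carboxylates. Wittig reaction of 3 with Ph3P=CHCO2Et should give ethyl 5-iodoferulate F1. Syringaldehyde 1 is silylated (TBSCl, imidazole, DMF) to the silyloxy aldehyde F2 and reduced with NaBH4 to the benzyl alcohol F3. Mitsunobu etherification of F1 with F3 (PPh3, DIAD) should give the aryl benzyl ether F4. Palladium-catalysed coupling of its C–I bond with ethyl diazoacetate (Pd(PPh3)4, Ag2CO3, Et3N, toluene, rt) should give the aryldiazoacetate F5. The chiral dirhodium tetracarboxylate Rh2(S-DOSP)4, dirhodium tetrakis[(S)-N-(4-dodecylphenylsulfonyl)prolinate], or its antipode, whichever gives 2S, should insert the carbenoid into the benzylic C–H bond of the ether and give the cis ester F6. DBU then epimerises C3 to the trans ester F7. i-Bu2AlH reduces both esters to the silyl-protected diol F8, and n-Bu4NF removes the silyl group to give 8.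

2. Step 6.
 - What may go wrong: phenols may be alkylated in competition with the carboxylate once the acid runs low; the activated cinnamyl-type alcohol may ionise and give allylic transposition; the second esterification at the β-branched C3–CH2OH may stall.
 - Fallback (sets out from 8, returns at 10): the ring C phenol is masked and protected acid is used. Phenoxide-selective acetylation (Ac2O, aq. NaOH, THF, 0 °C) should give the aryl acetate diol F9. Carbodiimide esterification of both alcohols with 4-acetoxybenzoic acid (EDC·HCl, DMAP, CH2Cl2) should give the triacetate F10. Pyrrolidine (THF, rt) cleaves the three aryl acetates by aminolysis, leaving the two alkyl benzoates, to give 10.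

3. Step 2.
 - What may go wrong: the electron-rich vinylphenol may polymerise or oxidise at the coupling temperature, arylation may occur in part at the internal alkene carbon, and oxidative addition into the iodophenoxide may be slow.
 - Fallback (sets out from 2, returns at 4): the C–C bond is made by Suzuki–Miyaura coupling with fixed regiochemistry. Cross-metathesis of 2 with 4,4,5,5-tetramethyl-2-vinyl-1,3,2-dioxaborolane using the second-generation Grubbs catalyst RuCl2(=CHPh)(H2IMes)(PCy3) in CH2Cl2 at 40 °C should give the (E)-styrylboronate F11. Coupling of F11 with 3 (PdCl2(dppf), K2CO3, dioxane–water, 70 °C) gives 4.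

**Further compounds**

F1 | step 3 | ethyl (E)-3-(4-hydroxy-3-iodo-5-methoxyphenyl)prop-2-enoate (ethyl 5-iodoferulate) | CCOC(=O)/C=C/c1cc(I)c(O)c(OC)c1
F2 | step 3 | 4-(tert-butyldimethylsilyloxy)-3,5-dimethoxybenzaldehyde | COc1cc(C=O)cc(OC)c1O[Si](C)(C)C(C)(C)C
F3 | step 3 | [4-(tert-butyldimethylsilyloxy)-3,5-dimethoxyphenyl]methanol | COc1cc(CO)cc(OC)c1O[Si](C)(C)C(C)(C)C
F4 | step 3 | ethyl (E)-3-[4-[[4-(tert-butyldimethylsilyloxy)-3,5-dimethoxyphenyl]methoxy]-3-iodo-5-methoxyphenyl]prop-2-enoate | CCOC(=O)/C=C/c1cc(I)c(OCc2cc(OC)c(O[Si](C)(C)C(C)(C)C)c(OC)c2)c(OC)c1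
F5 | step 3 | ethyl 2-diazo-2-[2-[[4-(tert-butyldimethylsilyloxy)-3,5-dimethoxyphenyl]methoxy]-5-[(E)-3-ethoxy-3-oxoprop-1-enyl]-3-methoxyphenyl]acetate | CCOC(=O)/C=C/c1cc(C(=[N+]=[N-])C(=O)OCC)c(OCc2cc(OC)c(O[Si](C)(C)C(C)(C)C)c(OC)c2)c(OC)c1
F6 | step 3 | ethyl (2S,3R)-2-[4-(tert-butyldimethylsilyloxy)-3,5-dimethoxyphenyl]-5-[(E)-3-ethoxy-3-oxoprop-1-enyl]-7-methoxy-2,3-dihydro-1-benzofuran-3-carboxylate (cis) | COc1cc([C@H]2Oc3c(OC)cc(/C=C/C(=O)OCC)cc3[C@H]2C(=O)OCC)cc(OC)c1O[Si](C)(C)C(C)(C)C
F7 | step 3 | ethyl (2S,3S)-2-[4-(tert-butyldimethylsilyloxy)-3,5-dimethoxyphenyl]-5-[(E)-3-ethoxy-3-oxoprop-1-enyl]-7-methoxy-2,3-dihydro-1-benzofuran-3-carboxylate (trans) | COc1cc([C@H]2Oc3c(OC)cc(/C=C/C(=O)OCC)cc3[C@@H]2C(=O)OCC)cc(OC)c1O[Si](C)(C)C(C)(C)C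
F8 | step 3 | (E)-3-[(2S,3R)-2-[4-(tert-butyldimethylsilyloxy)-3,5-dimethoxyphenyl]-3-(hydroxymethyl)-7-methoxy-2,3-dihydro-1-benzofuran-5-yl]prop-2-en-1-ol | COc1cc([C@H]2Oc3c(OC)cc(/C=C/CO)cc3[C@@H]2CO)cc(OC)c1O[Si](C)(C)C(C)(C)C
F9 | step 6 | 4-[(2S,3R)-3-(hydroxymethyl)-5-[(E)-3-hydroxyprop-1-enyl]-7-methoxy-2,3-dihydro-1-benzofuran-2-yl]-2,6-dimethoxyphenyl acetate | COc1cc([C@H]2Oc3c(OC)cc(/C=C/CO)cc3[C@@H]2CO)cc(OC)c1OC(C)=O
F10 | step 6 | [(2S,3R)-2-(4-acetoxy-3,5-dimethoxyphenyl)-5-[(E)-3-(4-acetoxybenzoyloxy)prop-1-enyl]-7-methoxy-2,3-dihydro-1-benzofuran-3-yl]methyl 4-acetoxybenzoate | COc1cc([C@H]2Oc3c(OC)cc(/C=C/COC(=O)c4ccc(OC(C)=O)cc4)cc3[C@@H]2COC(=O)c2ccc(OC(C)=O)cc2)cc(OC)c1OC(C)=O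
F11 | step 2 | 2,6-dimethoxy-4-[(E)-2-(4,4,5,5-tetramethyl-1,3,2-dioxaborolan-2-yl)ethenyl]phenol | COc1cc(/C=C/B2OC(C)(C)C(C)(C)O2)cc(OC)c1O
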